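Assumption: the stereodescriptors describe the head-to-tail, all-trans cyclobutane (r-1,t-2,c-3,t-4: both aroyl groups on one face, both phenyls on the other). This isomer has two mirror planes and is achiral (meso), so the given SMILES is the only stereoisomer of that relative configuration and only relative stereocontrol is needed.

**Retrosynthetic overview**
- Target ⇒ two molecules of (E)-2',4'-dihydroxychalcone by a head-to-tail retro-[2+2]: each ring bond joins Cα of one chalcone to Cβ of the other. The cyclobutane is the only ring formed and it is formed last.
- Chalcone ⇒ 2,4-dihydroxyacetophenone + benzaldehyde by Claisen–Schmidt condensation, phenols left free.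
- Rather than protect / UV-irradiate / deprotect, the free 2'-OH/C=O chelate is used as the handle for Lewis-acid-enabled visible-light triplet sensitisation, so both C–C bonds and all four stereocentres arise in one step from the unprotected chalcone.

**Step 1**
Reactants: 1 2,4-dihydroxyacetophenone; 2 benzaldehyde
Product: 4 (E)-2',4'-dihydroxychalcone, via aldol adduct 3 (not isolated)
Conditions: KOH (50% aq, 6 equiv), EtOH, 0 °C to rt, 36 h; then cold 2 M HCl to pH 3; recrystallise (EtOH/H2O)
Reagents that add atoms: none
Why: Claisen–Schmidt (crossed aldol) condensation: the methyl ketone enolate adds to the non-enolisable aldehyde to give aldol 3, and E1cB loss of hydroxide gives the conjugated E-alkene under thermodynamic control; the phenoxides formed in KOH return as free phenols on acidification, so no protecting groups are needed.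

**Step 2**
Reactants: 4 (E)-2',4'-dihydroxychalcone (two molecules)
Product: 6 r-1,t-2,c-3,t-4-1,3-bis(2,4-dihydroxybenzoyl)-2,4-diphenylcyclobutane (target), via triplet 1,4-diradical 5 (not isolated)
Conditions: Sc(OTf)3 (10 mol%), t-Bu-PyBox (12 mol%; either enantiomer or racemic, the product is achiral), Ru(bpy)3(PF6)2 (2.5 mol%), i-PrOAc/MeCN 3:1 (0.5 M in 4), degassed, blue LEDs (450 nm), 20 °C, 24–48 h; chromatography, then crystallisation
Reagents that add atoms: none
Why: Proposed new method: Sc(III) chelation of the 2'-hydroxy ketone replaces the proton that otherwise drains the excited state by intramolecular proton transfer and lowers the triplet energy of bound 4 (roughly 54 to 33 kcal/mol) below that of excited Ru(bpy)3 2+ (about 46–49), so only the chelate is sensitised and the saturated product is not re-excited ([2+2] photocycloaddition, triplet enone photodimerisation); Cα of the twisted triplet bonds to Cβ of a second molecule of 4 through an open, staggered transition state that places the aroyl and phenyl groups across the new bond trans, giving 1,4-diradical 5 (head-to-tail; the bulky PyBox–Sc-bound aroyl group is meant to disfavour the alternative bond between the two aroyl-bearing α-carbons, and this is the unproven part), and the two radical centres of 5 rotate before intersystem crossing and close from the least crowded conformer, so every substituent ends trans to both neighbours and all four stereocentres are set in this step (the product is meso, so both enantiomers of 5 converge); closest known reaction type: Lewis-acid-catalysed, Ru-sensitised intermolecular [2+2] photocycloaddition of 2'-hydroxychalcones with alkenes, which gives trans,trans cyclobutanes.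

**Compound list**
1 | 2,4-dihydroxyacetophenone, 1-(2,4-dihydroxyphenyl)ethan-1-one | CC(=O)c1ccc(O)cc1O | starting material
2 | benzaldehyde | O=Cc1ccccc1 | starting material
3 | aldol adduct, 1-(2,4-dihydroxyphenyl)-3-hydroxy-3-phenylpropan-1-one (racemic, present as its potassium phenoxide) | O=C(CC(O)c1ccccc1)c1ccc(O)cc1O | intermediate
4 | (E)-2',4'-dihydroxychalcone, (2E)-1-(2,4-dihydroxyphenyl)-3-phenylprop-2-en-1-one | O=C(/C=C/c1ccccc1)c1ccc(O)cc1O | intermediate
5 | triplet 1,4-diradical: Cα of one chalcone unit bonded to Cβ of the other, benzylic radical on the first unit's Cβ, α-keto radical on the second unit's Cα, the two new sp3 carbons in the relative configuration that becomes trans in the ring (racemic, one enantiomer drawn) | O=C(c1ccc(O)cc1O)[C@H]([C@@H](c1ccccc1)[CH]C(=O)c1ccc(O)cc1O)[CH]c1ccccc1 | intermediate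
6 | r-1,t-2,c-3,t-4-1,3-bis(2,4-dihydroxybenzoyl)-2,4-diphenylcyclobutane (head-to-tail, all-trans, meso) | O=C(c1ccc(O)cc1O)[C@H]1[C@H](c2ccccc2)[C@@H](C(=O)c2ccc(O)cc2O)[C@@H]1c1ccccc1 | target

**Step count and risk**
Total steps: 2. Longest linear sequence: 2. The route has only two steps, so only two can be ranked.

Most likely to fail, first: step 2. Sensitised dimerisations of simple chalcones are known to favour the head-to-head all-trans isomer, and the head-to-tail preference claimed here rests only on the steric argument, so 6 may be the minor regioisomer and the step is expected to be yield-limiting. A second failure mode is E/Z isomerisation followed by Lewis-acid-promoted cyclisation to 7-hydroxyflavanone. Fallback, setting out from 4 and returning at 6: abandon chelation and sensitisation in favour of covalent O-protection and direct excitation. Acetylate both phenols of 4 (Ac2O, pyridine, cat. DMAP, rt) to (E)-2',4'-diacetoxychalcone F1, which has no chelated proton and can be excited directly. Irradiate a degassed, concentrated benzene solution of F1 at 365 nm, the unsensitised manifold in which head-to-tail chalcone dimers are classically obtained alongside head-to-head ones. Isolate the all-trans head-to-tail tetraacetate, r-1,t-2,c-3,t-4-1,3-bis(2,4-diacetoxybenzoyl)-2,4-diphenylcyclobutane F2, by chromatography and crystallisation, then remove the four acetates with K2CO3 in MeOH at rt to reach 6.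

Second: step 1. The dianion of 1 is a sluggish aldol donor, so conversion can be low, and careless acidification can cyclise 4 to the flavanone. Fallback, setting out from 1 and returning at 4: mask the 4-OH so that only a monoanion has to enolise. Alkylate 1 selectively at the non-chelated 4-OH (MOMCl, K2CO3, acetone, rt) to 1-[2-hydroxy-4-(methoxymethoxy)phenyl]ethan-1-one F3. Condense F3 with 2 (KOH, EtOH, rt) to (E)-2'-hydroxy-4'-(methoxymethoxy)chalcone F4, and cleave the acetal (3 M HCl, MeOH, 50 °C) to give 4.

**Further compounds**
F1 | step 2 | (E)-2',4'-diacetoxychalcone | CC(=O)Oc1ccc(C(=O)/C=C/c2ccccc2)c(OC(C)=O)c1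
F2 | step 2 | r-1,t-2,c-3,t-4-1,3-bis(2,4-diacetoxybenzoyl)-2,4-diphenylcyclobutane | O=C(c1ccc(OC(C)=O)cc1OC(C)=O)[C@H]1[C@H](c2ccccc2)[C@@H](C(=O)c2ccc(OC(C)=O)cc2OC(C)=O)[C@@H]1c1ccccc1
F3 | step 1 | 1-[2-hydroxy-4-(methoxymethoxy)phenyl]ethan-1-one | CC(=O)c1ccc(OCOC)cc1O
F4 | step 1 | (E)-2'-hydroxy-4'-(methoxymethoxy)chalcone | O=C(/C=C/c1ccccc1)c1ccc(OCOC)cc1O
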